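**Retrosynthetic overview**
- The crotonate ester and the free C15 alcohol are installed last, on an 8‑hydroxy, 15‑O‑silyl tricyclic lactone.
- Key disconnection: the C6–C7 and O6–C12 bonds are cut together. An acyclic vinyl‑epoxide enal closes reductively to the ten‑membered carbocycle and the γ‑lactone in one flask, and C8 controls C7 and C6.
- The vinyl epoxide comes from an E‑dienoate by reagent‑controlled epoxidation, which sets C8.
- The furanone is stitched at C3 from carbon monoxide, a Z‑iodoenal (C4–C6, C15) and an ethynyl carbinol (C1, C2, C7–C14).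
- Ring order: furanone first, then carbocycle and lactone together. C10 comes from an asymmetric epoxidation of a C6 enynol, and C4=C5 from but‑2‑yne‑1,4‑diol.

Assumption: the SMILES is taken at face value, i.e. 6S,7S,8R,10R, a trans‑fused lactone and a 4Z alkene.

Germacrane atom labels are used: C1 ketone, C2=C3 furanone alkene, C4=C5, C6–O lactone, C7, C8–O ester, C9, C10 quaternary, C11–C13 methylene lactone, C14 methyl, C15 CH2OH.

**Step 1**
Reactants: 1 but-2-yne-1,4-diol
Product: 2 4-[(tert-butyldimethylsilyl)oxy]but-2-yn-1-ol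
Conditions: NaH (1.0 equiv), THF, 0 °C; t-BuMe2SiCl (1.0 equiv), 23 °C
Reagents that add atoms: tert-butyldimethylsilyl chloride, CC(C)(C)[Si](C)(C)Cl
Why: O‑silylation of the sparingly soluble monosodium alkoxide of a symmetrical diol stops at the mono ether, and no stereocentre is involved.

**Step 2**
Reactants: 2 4-[(tert-butyldimethylsilyl)oxy]but-2-yn-1-ol
Product: 3 (2Z)-4-[(tert-butyldimethylsilyl)oxy]-3-iodobut-2-en-1-ol
Conditions: NaAlH2(OCH2CH2OMe)2, Et2O, 0 → 23 °C; I2, THF, −78 °C
Reagents that add atoms: iodine, [I][I]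
Why: Hydroxyl‑directed trans‑hydroalumination puts aluminium on the distal alkyne carbon (C4), and iodinolysis with retention gives the Z‑iodoalkene, which fixes C6 cis to the later C3 substituent.

**Step 3**
Reactants: 3 (2Z)-4-[(tert-butyldimethylsilyl)oxy]-3-iodobut-2-en-1-ol
Product: 4 (2Z)-4-[(tert-butyldimethylsilyl)oxy]-3-iodobut-2-enal
Conditions: MnO2 (15 equiv), CH2Cl2, 23 °C, dark
Reagents that add atoms: none
Why: Allylic alcohol oxidation on neutral heterogeneous MnO2 leaves the vinyl iodide, the silyl ether and the Z geometry untouched.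

**Step 4**
Reactants: 5 (2E)-3-methylpent-2-en-4-yn-1-ol
Product: 6 [(2S,3S)-3-ethynyl-3-methyloxiran-2-yl]methanol
Conditions: Ti(OiPr)4 (10 mol %), L-(+)-diethyl tartrate (12 mol %), t-BuOOH, 4 Å sieves, CH2Cl2, −20 °C
Reagents that add atoms: tert-butyl hydroperoxide, CC(C)(C)OO
Why: In this Katsuki–Sharpless asymmetric epoxidation the L‑(+)‑tartrate catalyst gives the 2S,3S epoxide from this E‑3,3‑disubstituted allylic alcohol (same sense as geraniol), which sets the C10–O bond.

**Step 5**
Reactants: 6 [(2S,3S)-3-ethynyl-3-methyloxiran-2-yl]methanol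
Product: 7 (3R)-3-methylpent-4-yne-1,3-diol
Conditions: LiBHEt3 (3 equiv), THF, 0 → 23 °C; H2O
Reagents that add atoms: none
Why: SN2 hydride opening takes place at the secondary epoxide carbon (C9) and not at the quaternary one, so the C10–O bond is never broken and C10 emerges as the R tertiary carbinol.

**Step 6**
Reactants: 7 (3R)-3-methylpent-4-yne-1,3-diol; 8 methyl 2-(bromomethyl)prop-2-enoate
Product: 12 methyl (3E,6R)-6-hydroxy-6-methyl-2-methylideneoct-3-en-7-ynoate, via hydroxy aldehyde 9 (not isolated), via phosphonium bromide 10 (not isolated), via phosphorane 11 (not isolated)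
Conditions: TEMPO (10 mol %), PhI(OAc)2 (1.1 equiv), CH2Cl2, 23 °C; then PPh3, 8, K2CO3, CH2Cl2–H2O, 23 °C
Reagents that add atoms: methyl 2-(bromomethyl)prop-2-enoate (8), C=C(CBr)C(=O)OC
Why: TEMPO/PhI(OAc)2 oxidises only the primary alcohol, and the fragile β‑hydroxy aldehyde is trapped at once by a Wittig olefination with the semi‑stabilised allylic phosphorane made in the same flask, which reacts at its α‑carbon to give the E‑diene without touching C10.

**Step 7**
Reactants: 4 (2Z)-4-[(tert-butyldimethylsilyl)oxy]-3-iodobut-2-enal; 12 methyl (3E,6R)-6-hydroxy-6-methyl-2-methylideneoct-3-en-7-ynoate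
Product: 14 methyl (3E)-5-[(2R)-5-{(2Z)-1-[(tert-butyldimethylsilyl)oxy]-4-oxobut-2-en-2-yl}-2-methyl-3-oxo-2,3-dihydrofuran-2-yl]-2-methylidenepent-3-enoate, via hydroxy ynone 13 (not isolated)
Conditions: PdCl2(PPh3)2 (5 mol %), CuI (1 mol %), Et3N (2.5 equiv), THF, CO (5 atm), 25 °C; vent, evaporate, wet toluene, filter; (Ph3P)AuCl/AgOTf (5 mol % each), 25 °C
Reagents that add atoms: carbon monoxide, [C-]#[O+] (its carbon becomes C3); water, O (its oxygen ends as the C1 ketone oxygen, and the oxygen of CO leaves again as water)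
Why: Carbonylative Sonogashira coupling (oxidative addition with retention, CO insertion, alkynyl transfer) gives a 4‑hydroxy‑2‑ynone, and cationic gold then effects the known conjugate hydration/cyclodehydration of such ynones to 3(2H)‑furanones, so the carbinol oxygen becomes the ring oxygen and C10 keeps its configuration.

**Step 8**
Reactants: 14 (furanone dienoate enal)
Product: 15 methyl 2-[(2R,3R)-3-{[(2R)-5-{(2Z)-1-[(tert-butyldimethylsilyl)oxy]-4-oxobut-2-en-2-yl}-2-methyl-3-oxo-2,3-dihydrofuran-2-yl]methyl}oxiran-2-yl]prop-2-enoate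
Conditions: D-fructose-derived Shi ketone (30 mol %), KHSO5 (as 2KHSO5·KHSO4·K2SO4), K2CO3, Bu4NHSO4, MeCN–CH2(OMe)2 / aq. Na2B4O7 buffer, 0 °C
Reagents that add atoms: potassium peroxymonosulfate, [K+].[O-]S(=O)(=O)OO
Why: In this Shi asymmetric epoxidation the chiral dioxirane attacks the only alkene that is not strongly deactivated (trans C7=C8) through the spiro transition state that gives R,R‑epoxides from trans‑alkenes, which sets C8 as R.

**Step 9 (key step)**
Reactants: 15 (vinyl epoxide enal)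
Product: 18 (2Z,4S,8S,9R,11R)-2-{[(tert-butyldimethylsilyl)oxy]methyl}-9-hydroxy-11-methyl-7-methylidene-5,14-dioxatricyclo[9.2.1.0(4,8)]tetradeca-1(13),2-diene-6,12-dione, via allylic iodide 16 (not isolated), via silyl lactone 17 (not isolated)
Conditions: Me3SiCl (1.05 equiv), LiI (3 equiv), THF, −40 → 0 °C; added over 10 h to CrCl2 (6 equiv), THF, 0.002 M, 23 °C; 10 % aq. citric acid, 1 h
Reagents that add atoms: chlorotrimethylsilane, C[Si](C)(C)Cl; lithium iodide, [Li+].[I-] (their atoms are carried only by 16 and 17)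
Why: Proposed new method: Me3SiI opens the acrylate‑substituted vinyl epoxide (SN2′ or SN2, both converge) to an allylic iodide whose C8–O bond is untouched and masked as a silyl ether that neither leaves nor acylates; two equivalents of divalent chromium convert it into a γ‑substituted allylchromium that adds through C7 to the tethered enal in a chair transition state (C8–H eclipsing the alkene, attack anti to OSiMe3, anti C6/C7 topology) to set 7S and 6S; the trivalent chromium alkoxide on O6 then displaces methoxide, so the ten‑membered carbocycle and the trans γ‑lactone form in one flask; the closest known reactions are the CrCl2/LiI coupling of 1,3‑diene monoepoxides with aldehydes (Takai–Utimoto) and Nozaki–Hiyama‑type macrocyclisations of 2‑(halomethyl)enoates to trans‑fused germacranolide lactones.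

**Step 10**
Reactants: 18 (hydroxy lactone); 19 (2E)-but-2-enoic anhydride
Product: 20 (2Z,4S,8S,9R,11R)-2-{[(tert-butyldimethylsilyl)oxy]methyl}-11-methyl-7-methylidene-6,12-dioxo-5,14-dioxatricyclo[9.2.1.0(4,8)]tetradeca-1(13),2-dien-9-yl (2E)-but-2-enoate
Conditions: 19 (3 equiv), DMAP (0.2 equiv), iPr2NEt, CH2Cl2, 0 → 23 °C
Reagents that add atoms: (2E)-but-2-enoic anhydride (19), C/C=C/C(=O)OC(=O)/C=C/C
Why: DMAP‑catalysed acylation of the only free hydroxyl proceeds at oxygen, so C8 is retained, and the anhydride avoids the ketene pathway that deconjugates crotonyl chloride.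

**Step 11**
Reactants: 20 (silyl crotonate)
Product: 21 (2Z,4S,8S,9R,11R)-2-(hydroxymethyl)-11-methyl-7-methylidene-6,12-dioxo-5,14-dioxatricyclo[9.2.1.0(4,8)]tetradeca-1(13),2-dien-9-yl (2E)-but-2-enoate (target)
Conditions: HF·pyridine, pyridine–THF, 0 °C
Reagents that add atoms: none
Why: Buffered fluoride desilylation of the primary allylic silyl ether is acidic enough to spare the methylene lactone, the crotonate and the furanone, and it touches no stereocentre.

**Compound list**

| No. | Name | SMILES | Role |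
|---|---|---|---|
| 1 | but-2-yne-1,4-diol | OCC#CCO | starting material |
| 2 | 4-[(tert-butyldimethylsilyl)oxy]but-2-yn-1-ol | OCC#CCO[Si](C)(C)C(C)(C)C | intermediate |
| 3 | (2Z)-4-[(tert-butyldimethylsilyl)oxy]-3-iodobut-2-en-1-ol | OC/C=C(\I)CO[Si](C)(C)C(C)(C)C | intermediate |
| 4 | (2Z)-4-[(tert-butyldimethylsilyl)oxy]-3-iodobut-2-enal | O=C/C=C(\I)CO[Si](C)(C)C(C)(C)C | intermediate |
| 5 | (2E)-3-methylpent-2-en-4-yn-1-ol | C#C/C(C)=C/CO | starting material |
| 6 | [(2S,3S)-3-ethynyl-3-methyloxiran-2-yl]methanol | C#C[C@]1(C)O[C@H]1CO | intermediate |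
| 7 | (3R)-3-methylpent-4-yne-1,3-diol | C#C[C@](C)(O)CCO | intermediate |
| 8 | methyl 2-(bromomethyl)prop-2-enoate | C=C(CBr)C(=O)OC | starting material |
| 9 | (3R)-3-hydroxy-3-methylpent-4-ynal | C#C[C@](C)(O)CC=O | intermediate |
| 10 | [2-(methoxycarbonyl)prop-2-en-1-yl]triphenylphosphonium bromide | C=C(C[P+](c1ccccc1)(c1ccccc1)c1ccccc1)C(=O)OC.[Br-] | intermediate |
| 11 | methyl 2-[(triphenyl-λ5-phosphanylidene)methyl]prop-2-enoate | C=C(C=P(c1ccccc1)(c1ccccc1)c1ccccc1)C(=O)OC | intermediate |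
| 12 | methyl (3E,6R)-6-hydroxy-6-methyl-2-methylideneoct-3-en-7-ynoate | C#C[C@](C)(O)C/C=C/C(=C)C(=O)OC | intermediate |
| 13 | methyl (3E,6R,10Z)-10-{[(tert-butyldimethylsilyl)oxy]methyl}-6-hydroxy-6-methyl-2-methylidene-9,12-dioxododeca-3,10-dien-7-ynoate | O=C/C=C(/CO[Si](C)(C)C(C)(C)C)C(=O)C#C[C@](C)(O)C/C=C/C(=C)C(=O)OC | intermediate |
| 14 | furanone dienoate enal (name in step 7; 10R, 4Z, 7E) | O=C/C=C(/CO[Si](C)(C)C(C)(C)C)C1=CC(=O)[C@@](C)(C/C=C/C(=C)C(=O)OC)O1 | intermediate |
| 15 | vinyl epoxide enal (name in step 8; 7R,8R,10R) | O=C/C=C(/CO[Si](C)(C)C(C)(C)C)C1=CC(=O)[C@@](C)(C[C@H]2O[C@@H]2C(=C)C(=O)OC)O1 | intermediate |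
| 16 | methyl (2Z,4R)-5-[(2R)-5-{(2Z)-1-[(tert-butyldimethylsilyl)oxy]-4-oxobut-2-en-2-yl}-2-methyl-3-oxo-2,3-dihydrofuran-2-yl]-2-(iodomethyl)-4-[(trimethylsilyl)oxy]pent-2-enoate | O=C/C=C(/CO[Si](C)(C)C(C)(C)C)C1=CC(=O)[C@@](C)(C[C@@H](O[Si](C)(C)C)/C=C(\CI)C(=O)OC)O1 | intermediate |
| 17 | 8-O-trimethylsilyl ether of 18 (same spatial arrangement) | C=C1C(=O)O[C@H]2/C=C(/CO[Si](C)(C)C(C)(C)C)C3=CC(=O)[C@@](C)(C[C@@H](O[Si](C)(C)C)[C@H]12)O3 | intermediate |
| 18 | 8-hydroxy-15-O-TBS tricyclic lactone (name in step 9; 6S,7S,8R,10R) | C=C1C(=O)O[C@H]2/C=C(/CO[Si](C)(C)C(C)(C)C)C3=CC(=O)[C@@](C)(C[C@@H](O)[C@H]12)O3 | intermediate |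
| 19 | (2E)-but-2-enoic anhydride | C/C=C/C(=O)OC(=O)/C=C/C | starting material |
| 20 | 15-O-TBS ether of the target (name in step 10) | C=C1C(=O)O[C@H]2/C=C(/CO[Si](C)(C)C(C)(C)C)C3=CC(=O)[C@@](C)(C[C@@H](OC(=O)/C=C/C)[C@H]12)O3 | intermediate |
| 21 | CNP0225232.1 (name in step 11) | C=C1C(=O)O[C@H]2/C=C(/CO)C3=CC(=O)[C@@](C)(C[C@@H](OC(=O)/C=C/C)[C@H]12)O3 | target |

**Step count**
- Total steps: 11.
- Longest linear sequence: 8 (steps 4–6 or 1–3, then 7–11).

**Steps most likely to fail**

Step 9 is the riskiest. The failure modes are oligomerisation, 1,4‑elimination back to diene 14, strain in the furanone‑bridged transition state, and formation of the cis‑lactone. The fallback reverses the order of the two couplings; it sets out from 12 and 4 and returns at 18. Compound 12 is epoxidised as in step 8 to methyl 2-{(2R,3R)-3-[(2R)-2-hydroxy-2-methylbut-3-yn-1-yl]oxiran-2-yl}prop-2-enoate F3. Et3SiCl/LiI opens it to methyl (2Z,4R,6R)-6-hydroxy-2-(iodomethyl)-6-methyl-4-[(triethylsilyl)oxy]oct-2-en-7-ynoate F4. Nickel‑free CrCl2 then couples F4 intermolecularly with 4 to give the seco‑lactone vinyl iodide F5, whose diastereomers can be separated. A high‑dilution carbonylative Sonogashira reaction closes the ten‑membered hydroxy ynone F6, and cationic gold converts it transannularly into the 8‑O‑triethylsilyl tricyclic lactone F7. PPTS in MeOH finally frees 18. Here macrocycle and furanone are the rings made together. The danger in this variant is Heck‑type capture of the vinyl‑ or acylpalladium by the nearby methylene lactone.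

Step 7 is the second risk. The failure modes are direct (CO‑free) coupling, Z/E erosion of the ene‑dicarbonyl in 13, and poisoning of gold by amine or iodide residues. The fallback sets out from 12 and 4 and returns at 14. Compound 12 is stannylated (Bu3SnOMe, ZnBr2 cat., THF) to methyl (3E,6R)-6-hydroxy-6-methyl-2-methylidene-8-(tributylstannyl)oct-3-en-7-ynoate F2. This undergoes a base‑free and copper‑free carbonylative Stille coupling with 4 (Pd2(dba)3, AsPh3, CO). Compound 13 is then purified on silica and cyclised separately with the gold catalyst to 14.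

Step 6 is the third risk. The failure modes are retro‑aldol or dehydration of 9 in the basic biphasic medium, E/Z mixtures, and Diels–Alder dimerisation of the 2‑carbomethoxydiene. The fallback replaces the olefination by a cross‑coupling; it sets out from 7 and returns at 12. Compound 7 is oxidised to 9, which is used crude in a Takai olefination (CrCl2, CHI3, THF, 0 °C) to give (3R,5E)-6-iodo-3-methylhex-5-en-1-yn-3-ol F1. A base‑free Stille coupling with methyl 2-(tributylstannyl)prop-2-enoate (Pd2(dba)3, AsPh3, 23 °C) delivers 12 with the E geometry fixed by the iodide.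

**Further compounds**
F1 | step 6 | (3R,5E)-6-iodo-3-methylhex-5-en-1-yn-3-ol | C#C[C@](C)(O)C/C=C/I
F2 | step 7 | methyl (3E,6R)-6-hydroxy-6-methyl-2-methylidene-8-(tributylstannyl)oct-3-en-7-ynoate | CCCC[Sn](CCCC)(CCCC)C#C[C@](C)(O)C/C=C/C(=C)C(=O)OC
F3 | step 9 | methyl 2-{(2R,3R)-3-[(2R)-2-hydroxy-2-methylbut-3-yn-1-yl]oxiran-2-yl}prop-2-enoate | C#C[C@](C)(O)C[C@H]1O[C@@H]1C(=C)C(=O)OC
F4 | step 9 | methyl (2Z,4R,6R)-6-hydroxy-2-(iodomethyl)-6-methyl-4-[(triethylsilyl)oxy]oct-2-en-7-ynoate | C#C[C@](C)(O)C[C@@H](O[Si](CC)(CC)CC)/C=C(\CI)C(=O)OC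
F5 | step 9 | seco-lactone vinyl iodide (C6, C7, C8, C10 arranged as in 18; C4–I, C10–OH, ethynyl, 8-OSiEt3) | C=C1C(=O)O[C@@H](/C=C(\I)CO[Si](C)(C)C(C)(C)C)[C@@H]1[C@H](O[Si](CC)(CC)CC)C[C@@](C)(O)C#C
F6 | step 9 | ten-membered hydroxy ynone lactone (C3 ketone, C1≡C2, 10-OH, 8-OSiEt3) | C=C1C(=O)O[C@H]2/C=C(/CO[Si](C)(C)C(C)(C)C)C(=O)C#C[C@](C)(O)C[C@@H](O[Si](CC)(CC)CC)[C@H]12
F7 | step 9 | 8-O-triethylsilyl ether of 18 | C=C1C(=O)O[C@H]2/C=C(/CO[Si](C)(C)C(C)(C)C)C3=CC(=O)[C@@](C)(C[C@@H](O[Si](CC)(CC)CC)[C@H]12)O3
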